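**Fixed numbering:** 1–24 as in the compound list; 12 and 19 are intermediates that are not isolated.

## Analysis of the target

The target is a linear flavan-3-ol trimer, epicatechin 3-O-gallate-(4β→8)-epigallocatechin 3-O-gallate-(4β→8)-catechin 3-O-gallate. It consists of three 2-arylchroman units (rings A, C and B in each), joined by two C4–C8 bonds, and each C3 oxygen carries a galloyl ester. There are eight stereocentres. C2, C3 and C4 of the top and of the middle unit are 2,3-cis-3,4-trans (C2 aryl and C3 oxygen α, C4 aryl β), and C2 and C3 of the bottom unit are 2,3-trans. Twenty-two free phenols make the compound prone to oxidation, the interflavan bonds ionise in strong acid, C2 epimerises under base once ring B phenols are free, and the gallates are base-labile, so every phenol has to stay masked until a final neutral step. The difficulty lies in the two 4β interflavan bonds with unambiguous C8 (not C6) connectivity, in the three different units, and in the cis-placed gallate of the top unit. Five stereocentres can be taken from the chirality pool, leaving C4 of the middle unit and the three centres of the top unit to be made. The strategy rests on ring C of the top unit: O1, C2, C3 and C4, with the catechol on C2, the gallate on C3 and C8 of the middle unit on C4, form the [4+2] adduct of an o-quinone methide (O1=C8a–C4a=C4) and a (Z)-enol gallate (C2=C3).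

## Retrosynthetic reasoning

**24 to 23.** The twenty-two O–benzyl bonds are cut last, because the free polyphenol tolerates neither base nor oxidants nor chromatography on silica. The forward step must remove all of them by hydrogenolysis without opening the pyran C2–O1 bonds or touching the three esters.

**23 to 21 and 22, then 21 to 20.** The ester C–O bonds at C3 of the middle and bottom units are cut to diol 21 and acid chloride 22, and the diol is traced to bis-silyl ether 20. These two positions cannot carry esters earlier, since an aryllithium is used on the dimer. The top gallate needs no such detour because it arrives with the cycloaddition. The forward steps must free two hindered secondary alcohols without disturbing the top ester and then acylate them with retention.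

**20 to 19 and 18, and 19 to 14.** O1–C2 and C3–C4 of the top ring C are cut in a retro-[4+2]. This is the only cut that removes a ring, three stereocentres and an ester in one operation, and it leaves a dimer whose stereocentres all come from natural flavanols or a standard coupling. It gives o-quinone methide 19, which comes from o-hydroxybenzhydrol 14 by dehydration, and (Z)-enol gallate 18. The forward reaction has to fix the regiochemistry (C3 to the methide carbon, O1 to the benzylic carbon), keep the alkene geometry, place the C4 aryl group trans to both new substituents and choose one diene face.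

**18 to 16 and 17, and 16 to 15.** The vinyl C–O bond of 18 is cut to alkyne 16 and acid 17, an anti-Markovnikov hydro-acyloxylation in the forward sense that must deliver the (Z) isomer. The alkyne carbon comes from aldehyde 15 by one-carbon homologation.

**14 to 13, and 13 to 12 and 11.** The O–allyl bond of 13 is cut first. Then the bond between C8 of the middle unit and the carbinol carbon is cut to aryllithium 12 and aldehyde 11. Here the aldehyde carbon becomes C4 of the top unit, and the position of the metal, inherited from the bromine of 8, guarantees C8 connectivity without any regiochemical question. Aldehyde 11 goes back to 10 and to 9 by two O-alkylations that exploit the chelated ortho hydroxyl.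

**8 to 7, and 7 to 4 and 6.** After removal of the two silyl groups, the interflavan C4–C8 bond is cut to a C4 cation equivalent 4 and the C8 nucleophile 6. This is the natural polarity of the bond, and the forward coupling sets the 4β centre by approach anti to the α substituents. The bromine of 4 serves twice, as a cap against self-condensation and as the later site of metalation.

**4 to 1, and 6 to 5.** Compound 4 is traced through 3 and 2 to (−)-epigallocatechin 1 by C4 oxidation, C8 bromination and O-benzylation. Compound 6 is the benzyl ether of (+)-catechin 5.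

## Alternatives that were turned down

**Alternative 1:** Ring A of the middle unit is disconnected at C8–C8a, C6–C7, C5–C6 and C4a–C8a into diazo ketone A1 and siloxyalkyne A2, which carries the complete top unit on the alkyne. In the forward sense, irradiation of A1 triggers a Wolff rearrangement to a vinylketene. This adds A2 by [2+2], opens by a 4π process and closes by a 6π process to phenol A3 (a Danheiser benzannulation).
- For: the C4–C8 connectivity exists before the arene does, so there is no C6/C8 question and no cationic chemistry at that bond. All four substituents of the new ring come out differentiated. On certainty of connectivity it is at least as strong as the chosen route.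
- Against: the step forms no stereocentre. After A3 the whole ring C of the middle unit with three stereocentres, the pyrogallol ring, the second interflavan bond and all three gallates are still missing. The middle unit can no longer be taken from 1, so its C2 and C3 need an asymmetric step. A2 itself needs a stereodefined 4-alkynylflavan.
- Comparison: the chosen route obtains the same connectivity guarantee from the bromine placed in 3 and carried to 12. It draws five stereocentres from the pool and is expected to be more than ten steps shorter.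

**Alternative 2:** The top ring C is cut at C4–C4a and O1–C2 to dimer enone A4 and phenol A5. In the forward sense, a chiral phosphoric acid directs the ortho carbon of A5 onto the β-carbon of A4, and cyclodehydration closes the ring as 4H-chromene A6.
- For: this reaction type is closer to established asymmetric catalysis than the chosen key step. Only one stereocentre (C4) has to be controlled. The acid can hold both partners, the phenol through its hydroxyl and the enone through its carbonyl, which the chosen key step cannot do because 18 has no hydrogen-bond donor.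
- Against: A6 still lacks the C2 and C3 centres and the gallate. Hydroboration–oxidation of the enol ether adds H and OH syn and would give the 2,3-trans alcohol, so C3 must then be inverted by oxidation and hydride reduction before acylation. That is four to five further steps on the most advanced material. The β-carbon of A4 bears a 2,6-dioxygenated aryl group and is a hindered, deactivated acceptor, and the enol ether of A6 is acid-labile.
- Comparison: the chosen cycloaddition reaches 20 directly with C2, C3, C4 and the ester in place, at the price of a harder stereochemical problem in one step.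

**Alternative 3:** O1–C2, C2–C3 and the interflavan C4–C8 bond are cut together, giving aldehyde A7 (identical with 15), phenolic (Z)-enol gallate A8 and dimer digallate A9. In the forward sense, a silyl triflate condenses A7 with the phenol of A8 to an O-aryl oxocarbenium ion. The enol ester carbon attacks it in a 6-endo Prins closure, and the C4 cation is captured by C8 of A9 to give A10 (identical with 23).
- For: it is the most convergent plan. It needs no silyl ethers and no late acylation, and ends one step from the target. The interflavan bond forms from a cyclic flavan-4-yl cation next to a C3 acyloxy group, the situation in which 4β selectivity is best understood; on 3,4-trans control it is stronger than the chosen route.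
- Against: two untested bond formations and three components share one flask. Electron-rich phenols and A7 tend to react at ring carbon rather than through an O-aryl oxocarbenium ion. A9 can intercept A7 or the oxocarbenium ion directly. A8 has a free phenol next to a (Z)-enol ester and is liable to acyl transfer. The 2,3-cis relation depends on a chair-like cationic closure with the ester axial. C8 versus C6 selectivity on A9 is no better than in a classical coupling.
- Comparison: the chosen route separates these events. The C8 bond is made by an organolithium at a position marked by bromine, and the ring is closed by one bimolecular cycloaddition from an isolable precursor. It pays for this with three extra steps at the end.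

Key step: step 13

## Assumptions

- Assumption: 3,4-bis(benzyloxy)benzaldehyde 15 and 3,4,5-tris(benzyloxy)benzoic acid 17 are catalogue compounds and are taken as purchased.
- Assumption: the carbinol centre made in step 9 is not controlled; 13 and 14 are carried as mixtures of both epimers (one is drawn), since both give the same quinone methide 19.
- Assumption: the enantiomer of the phosphoric acid is chosen to match the required diene face.

## Route

Step 1
Reactants: 1 (−)-epigallocatechin
Product: 2 5,7,3',4',5'-penta-O-benzyl-(−)-epigallocatechin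
Conditions: BnBr (5.5 equiv), K2CO3, DMF, 0 °C → rt, Ar
Reagents that add atoms: benzyl bromide, BrCc1ccccc1
Why: Williamson O-benzylation; carbonate deprotonates only the five phenols, and fast alkylation under argon protects the pyrogallol ring from oxidation and C2 from base-induced epimerisation.

Step 2
Reactants: 2 5,7,3',4',5'-penta-O-benzyl-(−)-epigallocatechin
Product: 3 8-bromo-5,7,3',4',5'-penta-O-benzyl-(−)-epigallocatechin
Conditions: NBS (1.0 equiv), CH2Cl2, −78 → −20 °C
Reagents that add atoms: N-bromosuccinimide, O=C1CCC(=O)N1Br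
Why: electrophilic aromatic bromination; in 5,7-dialkoxyflavans C8, between one benzyloxy group and the ring oxygen, is the most accessible activated carbon, whereas C6 lies between two benzyloxy groups and ring B is much less activated.

Step 3
Reactants: 3 8-bromo-5,7,3',4',5'-penta-O-benzyl-(−)-epigallocatechin
Product: 4 8-bromo-4β-(2-ethoxyethoxy)-5,7,3',4',5'-penta-O-benzyl-(−)-epigallocatechin (2,3-cis-3,4-trans)
Conditions: DDQ (2 equiv), 2-ethoxyethanol (5 equiv), CH2Cl2, rt
Reagents that add atoms: 2-ethoxyethanol, CCOCCO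
Why: DDQ abstracts hydride from C4, which is benzylic and ortho/para to the three ring A oxygens, and the cation is trapped by the alcohol on the β face, anti to the α groups at C2 and C3; this centre only carries the leaving group and is ionised again in step 5.

Step 4
Reactants: 5 (+)-catechin
Product: 6 5,7,3',4'-tetra-O-benzyl-(+)-catechin
Conditions: BnBr (4.4 equiv), K2CO3, DMF, 0 °C → rt, Ar
Reagents that add atoms: benzyl bromide, BrCc1ccccc1
Why: Williamson O-benzylation of the four phenols, as in step 1; the C3 alcohol stays free.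

Step 5
Reactants: 4 8-bromo-4β-(2-ethoxyethoxy)-penta-O-benzylepigallocatechin; 6 5,7,3',4'-tetra-O-benzyl-(+)-catechin
Product: 7 8-bromo-penta-O-benzylepigallocatechin-(4β→8)-tetra-O-benzylcatechin (both C3 hydroxyls free)
Conditions: TMSOTf (0.2 equiv), 6 (1.5 equiv), CH2Cl2, −78 °C; then Et3N
Reagents that add atoms: none
Why: Lewis-acid-mediated Friedel–Crafts coupling of a flavan-4-yl cation; C8 of 6 attacks the ring-A-stabilised cation anti to the α-oriented C2 aryl and C3 hydroxyl groups, which sets the 4β (3,4-trans) centre, and the bromine at C8 of 4 blocks self-condensation.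

Step 6
Reactants: 7 8-bromo-penta-O-benzylepigallocatechin-(4β→8)-tetra-O-benzylcatechin
Product: 8 bis-silyl ether of 7 (tert-butyldimethylsilyl on the C3 oxygen of both units)
Conditions: TBSOTf (3 equiv), 2,6-lutidine, CH2Cl2, 0 °C → rt
Reagents that add atoms: tert-butyldimethylsilyl triflate, CC(C)(C)[Si](C)(C)OS(=O)(=O)C(F)(F)F
Why: silyl triflate silylation of hindered secondary alcohols; both C3 hydroxyls are masked for the organolithium step with groups that fluoride removes later.

Step 7
Reactants: 9 2,4,6-trihydroxybenzaldehyde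
Product: 10 2,4-bis(benzyloxy)-6-hydroxybenzaldehyde
Conditions: BnBr (2.05 equiv), K2CO3 (2.2 equiv), DMF, 0 °C → rt
Reagents that add atoms: benzyl bromide, BrCc1ccccc1
Why: Williamson alkylation; the para hydroxyl and one ortho hydroxyl react, while the last ortho hydroxyl is tied to the formyl group by a hydrogen bond and is the least nucleophilic, so two equivalents should stop at 10.

Step 8
Reactants: 10 2,4-bis(benzyloxy)-6-hydroxybenzaldehyde
Product: 11 2-(allyloxy)-4,6-bis(benzyloxy)benzaldehyde
Conditions: allyl bromide (1.5 equiv), K2CO3, DMF, 60 °C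
Reagents that add atoms: allyl bromide, C=CCBr
Why: Williamson allylation of the chelated phenol under more forcing conditions; allyl survives the aryllithium addition and is later removed by palladium under neutral conditions, orthogonal to benzyl and silyl ethers.

Step 9
Reactants: 8 bis-silylated bromo dimer; 11 2-(allyloxy)-4,6-bis(benzyloxy)benzaldehyde
Product: 13 benzhydrol in which the carbinol carbon joins C8 of the epigallocatechin unit (in place of bromine) to C1 of the 2-(allyloxy)-4,6-bis(benzyloxy)phenyl ring (both carbinol epimers), via C8-aryllithium 12 (not isolated)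
Conditions: n-BuLi (1.05 equiv), THF, −78 °C; then 11 (1.3 equiv), −78 → −40 °C; aq. NH4Cl
Reagents that add atoms: none
Why: bromine–lithium exchange gives 12 exactly at the carbon marked by bromine, and 1,2-addition to the aldehyde forms the C8–carbinol bond; the new carbinol centre is uncontrolled and is erased in step 13.

Step 10
Reactants: 13 allyl-protected benzhydrol
Product: 14 o-hydroxybenzhydrol, the carbinol carbon now bearing a 2,4-bis(benzyloxy)-6-hydroxyphenyl ring (both carbinol epimers)
Conditions: Pd(PPh3)4 (5 mol %), morpholine (5 equiv), THF, rt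
Reagents that add atoms: none
Why: Tsuji–Trost-type deallylation; zerovalent palladium ionises the allyl aryl ether and morpholine captures the π-allyl fragment, which frees the phenol under neutral conditions that leave the acid-sensitive benzhydrol, the benzyl ethers and the silyl ethers intact.

Step 11
Reactants: 15 3,4-bis(benzyloxy)benzaldehyde
Product: 16 1,2-bis(benzyloxy)-4-ethynylbenzene
Conditions: dimethyl (1-diazo-2-oxopropyl)phosphonate, K2CO3, MeOH/THF, rt
Reagents that add atoms: dimethyl (1-diazo-2-oxopropyl)phosphonate, CC(=O)C(=[N+]=[N-])P(=O)(OC)OC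
Why: Seyferth–Gilbert homologation in the Ohira–Bestmann variant; methanolysis of the reagent releases the diazomethylphosphonate anion, which turns the aldehyde into the terminal alkyne under mild base.

Step 12
Reactants: 16 1,2-bis(benzyloxy)-4-ethynylbenzene; 17 3,4,5-tris(benzyloxy)benzoic acid
Product: 18 (Z)-2-[3,4-bis(benzyloxy)phenyl]ethenyl 3,4,5-tris(benzyloxy)benzoate
Conditions: Ru(methallyl)2(dppb) (2 mol %), toluene, 50 °C
Reagents that add atoms: none
Why: ruthenium-catalysed anti-Markovnikov hydro-acyloxylation of a terminal aryl alkyne; the carboxylate adds to the α-carbon of a ruthenium vinylidene and protonolysis gives the (Z)-enol ester, the geometry that later becomes the 2,3-cis relation.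

Step 13
Reactants: 14 o-hydroxybenzhydrol; 18 (Z)-enol gallate
Product: 20 hexadeca-O-benzyl trimer with the top unit closed as epicatechin 3-O-(tribenzylgallate) joined 4β→8 to the middle unit and silyl ethers at C3 of the middle and bottom units, via o-quinone methide 19 (not isolated)
Conditions: TRIP (10 mol %, the enantiomer that delivers 20), 18 (2 equiv), 5 Å MS, CH2Cl2, −20 °C → rt
Reagents that add atoms: none
Why: Proposed new method: the phosphoric acid (TRIP, the 3,3'-bis(2,4,6-triisopropylphenyl)-BINOL hydrogen phosphate) protonates the benzylic hydroxyl of 14, water is lost to the sieves and the hydrogen-bonded o-quinone methide 19, a 1-oxadiene, adds the electron-rich alkene of 18 in an inverse-demand hetero-Diels–Alder reaction. The closest known reaction type is the chiral-phosphoric-acid-catalysed [4+2] of in situ o-quinone methides with styrenes, enamides and enol ethers to 2,4-diarylchromans; a β-acyloxystyrene as the 2π partner and a methide carbon bearing a 2,6-dioxygenated aryl group lie outside it. Ring C of the top unit closes by intermolecular cycloaddition, C3 bonding to the methide carbon C4 and the quinone oxygen O1 to C2, concerted but asynchronous with the C3–C4 bond in advance. The regiochemistry is secured by the 3,4-bis(benzyloxy)phenyl group, which stabilises positive charge at C2 far better than the acyloxy group does at C3, so the styrene polarisation overrides the opposite enol ester polarisation. The cis relation of C2 and C3 is controlled by suprafacial addition across the (Z)-alkene, provided the addition stays concerted. The trans relation of C4 to both is controlled by the (Z)-methide geometry, in which the dimer aryl group turns toward the carbonyl oxygen to avoid allylic strain with the C5 benzyloxy group, together with endo placement of the aryl and galloyloxy groups of 18, which puts the outside methide hydrogen cis and the aryl trans to them. The absolute sense at all three centres depends on which diene face reacts, and this is chosen jointly by the chiral phosphate bound at the quinone oxygen and by the stereocentres of the flavan unit on the methide carbon. The step therefore needs endo and facial selectivity and a rate that outruns self-trapping of 19, for which the excess of 18 and the absence of other nucleophiles are the only safeguards.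

Step 14
Reactants: 20 bis-silylated trimer mono-gallate
Product: 21 trimer mono-gallate diol (free C3 hydroxyls on the middle and bottom units)
Conditions: HF·pyridine, pyridine, THF, 0 °C → rt
Reagents that add atoms: none
Why: fluoride-mediated desilylation; buffered HF·pyridine cleaves both secondary silyl ethers, while the aryl ester, the benzyl ethers and the interflavan bonds are stable in this weakly acidic medium.

Step 15
Reactants: 17 3,4,5-tris(benzyloxy)benzoic acid
Product: 22 3,4,5-tris(benzyloxy)benzoyl chloride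
Conditions: (COCl)2, DMF (cat.), CH2Cl2, 0 °C → rt
Reagents that add atoms: oxalyl chloride, ClC(=O)C(=O)Cl
Why: acid chloride formation through the chloroiminium species made from DMF and oxalyl chloride; benzyl ethers are inert.

Step 16
Reactants: 21 trimer mono-gallate diol; 22 3,4,5-tris(benzyloxy)benzoyl chloride
Product: 23 docosa-O-benzyl trimer tri-gallate (perbenzylated target)
Conditions: 22 (6 equiv), DMAP (cat.), pyridine, CH2Cl2, rt → 40 °C
Reagents that add atoms: none
Why: DMAP-catalysed acylation through the N-acylpyridinium ion, reactive enough for the hindered C3 hydroxyl of the middle unit; only O–acyl bonds form, so no stereocentre is touched.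

Step 17
Reactants: 23 docosa-O-benzyl trimer tri-gallate
Product: 24 CNP0321910.1, epicatechin 3-O-gallate-(4β→8)-epigallocatechin 3-O-gallate-(4β→8)-catechin 3-O-gallate
Conditions: H2 (1 atm), Pd(OH)2/C, THF/MeOH/H2O, rt
Reagents that add atoms: none
Why: hydrogenolysis of all twenty-two aryl benzyl ethers under neutral conditions; aryl benzyl ethers cleave much faster than the pyran C2–O1 bonds, and the esters and interflavan bonds are not affected.

## Compound list

1 | (−)-epigallocatechin | O[C@@H]1Cc2c(O)cc(O)cc2O[C@@H]1c1cc(O)c(O)c(O)c1 | starting material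
2 | 5,7,3',4',5'-penta-O-benzyl-(−)-epigallocatechin | O[C@@H]1Cc2c(OCc9ccccc9)cc(OCc9ccccc9)cc2O[C@@H]1c1cc(OCc9ccccc9)c(OCc9ccccc9)c(OCc9ccccc9)c1 | intermediate
3 | 8-bromo-5,7,3',4',5'-penta-O-benzyl-(−)-epigallocatechin | O[C@@H]1Cc2c(OCc9ccccc9)cc(OCc9ccccc9)c(Br)c2O[C@@H]1c1cc(OCc9ccccc9)c(OCc9ccccc9)c(OCc9ccccc9)c1 | intermediate
4 | 8-bromo-4β-(2-ethoxyethoxy)-5,7,3',4',5'-penta-O-benzyl-(−)-epigallocatechin | O[C@@H]1[C@@H](OCCOCC)c2c(OCc9ccccc9)cc(OCc9ccccc9)c(Br)c2O[C@@H]1c1cc(OCc9ccccc9)c(OCc9ccccc9)c(OCc9ccccc9)c1 | intermediate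
5 | (+)-catechin | O[C@H]1Cc2c(O)cc(O)cc2O[C@@H]1c1ccc(O)c(O)c1 | starting material
6 | 5,7,3',4'-tetra-O-benzyl-(+)-catechin | O[C@H]1Cc2c(OCc9ccccc9)cc(OCc9ccccc9)cc2O[C@@H]1c1ccc(OCc9ccccc9)c(OCc9ccccc9)c1 | intermediate
7 | 8-bromo-penta-O-benzylepigallocatechin-(4β→8)-tetra-O-benzylcatechin | O[C@@H]1[C@@H](c2c(OCc9ccccc9)cc(OCc9ccccc9)c3c2O[C@H](c7ccc(OCc9ccccc9)c(OCc9ccccc9)c7)[C@@H](O)C3)c2c(OCc9ccccc9)cc(OCc9ccccc9)c(Br)c2O[C@@H]1c7cc(OCc9ccccc9)c(OCc9ccccc9)c(OCc9ccccc9)c7 | intermediate
8 | bis(tert-butyldimethylsilyl) ether of 7 | CC(C)(C)[Si](C)(C)O[C@@H]1[C@@H](c2c(OCc9ccccc9)cc(OCc9ccccc9)c3c2O[C@H](c7ccc(OCc9ccccc9)c(OCc9ccccc9)c7)[C@@H](O[Si](C)(C)C(C)(C)C)C3)c2c(OCc9ccccc9)cc(OCc9ccccc9)c(Br)c2O[C@@H]1c7cc(OCc9ccccc9)c(OCc9ccccc9)c(OCc9ccccc9)c7 | intermediate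
9 | 2,4,6-trihydroxybenzaldehyde | O=Cc1c(O)cc(O)cc1O | starting material
10 | 2,4-bis(benzyloxy)-6-hydroxybenzaldehyde | O=Cc1c(O)cc(OCc9ccccc9)cc1OCc9ccccc9 | intermediate
11 | 2-(allyloxy)-4,6-bis(benzyloxy)benzaldehyde | O=Cc1c(OCC=C)cc(OCc9ccccc9)cc1OCc9ccccc9 | intermediate
12 | C8-aryllithium of the bis-silylated dimer | CC(C)(C)[Si](C)(C)O[C@@H]1[C@@H](c2c(OCc9ccccc9)cc(OCc9ccccc9)c3c2O[C@H](c7ccc(OCc9ccccc9)c(OCc9ccccc9)c7)[C@@H](O[Si](C)(C)C(C)(C)C)C3)c2c(OCc9ccccc9)cc(OCc9ccccc9)c([Li])c2O[C@@H]1c7cc(OCc9ccccc9)c(OCc9ccccc9)c(OCc9ccccc9)c7 | intermediate (not isolated)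
13 | allyl-protected dimer benzhydrol (one carbinol epimer drawn) | CC(C)(C)[Si](C)(C)O[C@@H]1[C@@H](c2c(OCc9ccccc9)cc(OCc9ccccc9)c3c2O[C@H](c7ccc(OCc9ccccc9)c(OCc9ccccc9)c7)[C@@H](O[Si](C)(C)C(C)(C)C)C3)c2c(OCc9ccccc9)cc(OCc9ccccc9)c([C@H](O)c4c(OCC=C)cc(OCc9ccccc9)cc4OCc9ccccc9)c2O[C@@H]1c7cc(OCc9ccccc9)c(OCc9ccccc9)c(OCc9ccccc9)c7 | intermediate
14 | dimer o-hydroxybenzhydrol (one carbinol epimer drawn) | CC(C)(C)[Si](C)(C)O[C@@H]1[C@@H](c2c(OCc9ccccc9)cc(OCc9ccccc9)c3c2O[C@H](c7ccc(OCc9ccccc9)c(OCc9ccccc9)c7)[C@@H](O[Si](C)(C)C(C)(C)C)C3)c2c(OCc9ccccc9)cc(OCc9ccccc9)c([C@H](O)c4c(O)cc(OCc9ccccc9)cc4OCc9ccccc9)c2O[C@@H]1c7cc(OCc9ccccc9)c(OCc9ccccc9)c(OCc9ccccc9)c7 | intermediate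
15 | 3,4-bis(benzyloxy)benzaldehyde | O=Cc1ccc(OCc9ccccc9)c(OCc9ccccc9)c1 | starting material
16 | 1,2-bis(benzyloxy)-4-ethynylbenzene | C#Cc1ccc(OCc9ccccc9)c(OCc9ccccc9)c1 | intermediate
17 | 3,4,5-tris(benzyloxy)benzoic acid | OC(=O)c1cc(OCc9ccccc9)c(OCc9ccccc9)c(OCc9ccccc9)c1 | starting material
18 | (Z)-2-[3,4-bis(benzyloxy)phenyl]ethenyl 3,4,5-tris(benzyloxy)benzoate | O=C(O/C=C\c7ccc(OCc9ccccc9)c(OCc9ccccc9)c7)c8cc(OCc9ccccc9)c(OCc9ccccc9)c(OCc9ccccc9)c8 | intermediate
19 | (Z)-o-quinone methide of the dimer (aryl syn to the carbonyl) | CC(C)(C)[Si](C)(C)O[C@@H]1[C@@H](c2c(OCc9ccccc9)cc(OCc9ccccc9)c3c2O[C@H](c7ccc(OCc9ccccc9)c(OCc9ccccc9)c7)[C@@H](O[Si](C)(C)C(C)(C)C)C3)c2c(OCc9ccccc9)cc(OCc9ccccc9)c(/C=C4\C(=O)C=C(OCc9ccccc9)C=C4OCc9ccccc9)c2O[C@@H]1c7cc(OCc9ccccc9)c(OCc9ccccc9)c(OCc9ccccc9)c7 | intermediate (not isolated)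
20 | hexadeca-O-benzyl trimer, top 3-O-(tribenzylgallate), silyl ethers at C3 of middle and bottom units | CC(C)(C)[Si](C)(C)O[C@@H]1[C@@H](c2c(OCc9ccccc9)cc(OCc9ccccc9)c3c2O[C@H](c7ccc(OCc9ccccc9)c(OCc9ccccc9)c7)[C@@H](O[Si](C)(C)C(C)(C)C)C3)c2c(OCc9ccccc9)cc(OCc9ccccc9)c([C@H]3c4c(OCc9ccccc9)cc(OCc9ccccc9)cc4O[C@H](c7ccc(OCc9ccccc9)c(OCc9ccccc9)c7)[C@@H]3OC(=O)c8cc(OCc9ccccc9)c(OCc9ccccc9)c(OCc9ccccc9)c8)c2O[C@@H]1c7cc(OCc9ccccc9)c(OCc9ccccc9)c(OCc9ccccc9)c7 | intermediate
21 | hexadeca-O-benzyl trimer, top 3-O-(tribenzylgallate), free C3 hydroxyls on middle and bottom units | O[C@@H]1[C@@H](c2c(OCc9ccccc9)cc(OCc9ccccc9)c3c2O[C@H](c7ccc(OCc9ccccc9)c(OCc9ccccc9)c7)[C@@H](O)C3)c2c(OCc9ccccc9)cc(OCc9ccccc9)c([C@H]3c4c(OCc9ccccc9)cc(OCc9ccccc9)cc4O[C@H](c7ccc(OCc9ccccc9)c(OCc9ccccc9)c7)[C@@H]3OC(=O)c8cc(OCc9ccccc9)c(OCc9ccccc9)c(OCc9ccccc9)c8)c2O[C@@H]1c7cc(OCc9ccccc9)c(OCc9ccccc9)c(OCc9ccccc9)c7 | intermediate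
22 | 3,4,5-tris(benzyloxy)benzoyl chloride | O=C(Cl)c1cc(OCc9ccccc9)c(OCc9ccccc9)c(OCc9ccccc9)c1 | intermediate
23 | docosa-O-benzyl trimer tri-gallate | O=C(O[C@@H]1[C@@H](c2c(OCc9ccccc9)cc(OCc9ccccc9)c3c2O[C@H](c7ccc(OCc9ccccc9)c(OCc9ccccc9)c7)[C@@H](OC(=O)c8cc(OCc9ccccc9)c(OCc9ccccc9)c(OCc9ccccc9)c8)C3)c2c(OCc9ccccc9)cc(OCc9ccccc9)c([C@H]3c4c(OCc9ccccc9)cc(OCc9ccccc9)cc4O[C@H](c7ccc(OCc9ccccc9)c(OCc9ccccc9)c7)[C@@H]3OC(=O)c8cc(OCc9ccccc9)c(OCc9ccccc9)c(OCc9ccccc9)c8)c2O[C@@H]1c7cc(OCc9ccccc9)c(OCc9ccccc9)c(OCc9ccccc9)c7)c8cc(OCc9ccccc9)c(OCc9ccccc9)c(OCc9ccccc9)c8 | intermediate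
24 | CNP0321910.1 | O=C(O[C@@H]1[C@@H](c2c(O)cc(O)c3c2O[C@H](c2ccc(O)c(O)c2)[C@@H](OC(=O)c2cc(O)c(O)c(O)c2)C3)c2c(O)cc(O)c([C@H]3c4c(O)cc(O)cc4O[C@H](c4ccc(O)c(O)c4)[C@@H]3OC(=O)c3cc(O)c(O)c(O)c3)c2O[C@@H]1c1cc(O)c(O)c(O)c1)c1cc(O)c(O)c(O)c1 | target

## Step count and risks

Total step count: 17. Longest linear sequence: 11 steps (1, 2, 3, 5, 6, 9, 10, 13, 14, 16, 17).

**Step 13 (key step, proposed new method).** Three processes are most likely to go wrong.
- Poor control of endo approach and of the methide geometry would give the C4 epimer relative to C2 and C3, and poor facial selectivity against the stereocentres of the dimer would add further diastereomers.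
- The addition could become stepwise, with bond rotation in a C2 benzylic cation, which would erode the cis relation.
- The methide is stabilised by two oxygenated aryl groups and may add the alkene too slowly, so self-condensation or intramolecular arylation could take over.

The fallback is the known Lewis-acid coupling of a flavan-4-yl cation, which forms the C4–C8 bond instead of the ring. It sets out from 8. Bromine–lithium exchange (n-BuLi, THF, −78 °C) and quenching with methanol should give the debrominated bis-silylated dimer F1. Commercial (−)-epicatechin is benzylated as in step 4 to 5,7,3',4'-tetra-O-benzyl-(−)-epicatechin F2. This is oxidised with DDQ and 2-ethoxyethanol as in step 3 to its 4β-(2-ethoxyethoxy) ether F3, which is acylated with 22 (DMAP, pyridine) to the 3-O-(tribenzylgalloyl) 4-ether F4. Condensation of F1 with F4 (TMSOTf, CH2Cl2, −78 °C, near-equimolar) should join C4 of the cation to C8 of the epigallocatechin unit of F1, on the β face opposite the C3 ester and the C2 aryl group. It comes back to the route at 20.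

**Step 9.** The addition of the 2,6-dioxygenated aryllithium 12 to the hindered, electron-rich aldehyde 11 may be slow. That would leave time for proton transfer from benzylic ether positions, and the very ionisable benzhydrol could be lost on isolation. The fallback reverses the polarity and sets out from 8. The aryllithium 12 is quenched with DMF to the 8-formyl bis-silylated dimer F5. F5 is then treated with the bromomagnesium phenoxide of commercial 3,5-bis(benzyloxy)phenol (from EtMgBr, toluene), which adds through its ortho carbon in a magnesium chelate (ortho-hydroxyalkylation of a phenol). It comes back to the route at 14 and makes step 10 unnecessary.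

**Step 6.** Silylation of the C3 hydroxyl of the epigallocatechin unit may stall, because it sits axially between the C2 and C4 aryl groups; the mono-silyl ether would then be left. The fallback places the silyl groups before the coupling. From 4, TBSCl and imidazole in DMF should give the 3-O-silyl 4-ether F6. From 6, the same conditions should give 3-O-(tert-butyldimethylsilyl)-tetra-O-benzylcatechin F7. Coupling F6 with F7 under the conditions of step 5 comes back to the route at 8.

**Step 7.** Over-alkylation, under-alkylation and C-benzylation of the phloroglucinol core may give mixtures. The fallback protects everything and then unmasks one position. From 9, exhaustive benzylation (BnBr, K2CO3, DMF, 60 °C) should give 2,4,6-tris(benzyloxy)benzaldehyde F8. Chelation-controlled cleavage of one ortho benzyl ether with MgBr2·OEt2 in toluene/ether comes back to the route at 10.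

## Further compounds

F1 | step 13 | debrominated bis-silylated dimer, penta-O-benzylepigallocatechin-(4β→8)-tetra-O-benzylcatechin bis(tert-butyldimethylsilyl) ether | CC(C)(C)[Si](C)(C)O[C@@H]1[C@@H](c2c(OCc9ccccc9)cc(OCc9ccccc9)c3c2O[C@H](c7ccc(OCc9ccccc9)c(OCc9ccccc9)c7)[C@@H](O[Si](C)(C)C(C)(C)C)C3)c2c(OCc9ccccc9)cc(OCc9ccccc9)cc2O[C@@H]1c7cc(OCc9ccccc9)c(OCc9ccccc9)c(OCc9ccccc9)c7
F2 | step 13 | 5,7,3',4'-tetra-O-benzyl-(−)-epicatechin | O[C@@H]1Cc2c(OCc9ccccc9)cc(OCc9ccccc9)cc2O[C@@H]1c1ccc(OCc9ccccc9)c(OCc9ccccc9)c1
F3 | step 13 | 4β-(2-ethoxyethoxy)-5,7,3',4'-tetra-O-benzyl-(−)-epicatechin | O[C@@H]1[C@@H](OCCOCC)c2c(OCc9ccccc9)cc(OCc9ccccc9)cc2O[C@@H]1c1ccc(OCc9ccccc9)c(OCc9ccccc9)c1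
F4 | step 13 | 4β-(2-ethoxyethoxy)-5,7,3',4'-tetra-O-benzyl-(−)-epicatechin 3-O-[3,4,5-tris(benzyloxy)benzoate] | O=C(O[C@@H]1[C@@H](OCCOCC)c2c(OCc9ccccc9)cc(OCc9ccccc9)cc2O[C@@H]1c1ccc(OCc9ccccc9)c(OCc9ccccc9)c1)c8cc(OCc9ccccc9)c(OCc9ccccc9)c(OCc9ccccc9)c8
F5 | step 9 | 8-formyl bis-silylated dimer | CC(C)(C)[Si](C)(C)O[C@@H]1[C@@H](c2c(OCc9ccccc9)cc(OCc9ccccc9)c3c2O[C@H](c7ccc(OCc9ccccc9)c(OCc9ccccc9)c7)[C@@H](O[Si](C)(C)C(C)(C)C)C3)c2c(OCc9ccccc9)cc(OCc9ccccc9)c(C=O)c2O[C@@H]1c7cc(OCc9ccccc9)c(OCc9ccccc9)c(OCc9ccccc9)c7
F6 | step 6 | 8-bromo-3-O-(tert-butyldimethylsilyl)-4β-(2-ethoxyethoxy)-penta-O-benzylepigallocatechin | CC(C)(C)[Si](C)(C)O[C@@H]1[C@@H](OCCOCC)c2c(OCc9ccccc9)cc(OCc9ccccc9)c(Br)c2O[C@@H]1c1cc(OCc9ccccc9)c(OCc9ccccc9)c(OCc9ccccc9)c1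
F7 | step 6 | 3-O-(tert-butyldimethylsilyl)-5,7,3',4'-tetra-O-benzyl-(+)-catechin | CC(C)(C)[Si](C)(C)O[C@H]1Cc2c(OCc9ccccc9)cc(OCc9ccccc9)cc2O[C@@H]1c1ccc(OCc9ccccc9)c(OCc9ccccc9)c1
F8 | step 7 | 2,4,6-tris(benzyloxy)benzaldehyde | O=Cc1c(OCc9ccccc9)cc(OCc9ccccc9)cc1OCc9ccccc9
A1 | alternative 1 | (Z)-3-(benzyloxy)-5-(tert-butyldimethylsilyloxy)-1-diazopent-3-en-2-one | [N-]=[N+]=CC(=O)/C(OCc9ccccc9)=C/CO[Si](C)(C)C(C)(C)C
A2 | alternative 1 | 4β-[(triisopropylsilyloxy)ethynyl]-3-O-(tert-butyldimethylsilyl)-5,7,3',4'-tetra-O-benzylepicatechin | CC(C)[Si](C(C)C)(C(C)C)OC#C[C@H]3c4c(OCc9ccccc9)cc(OCc9ccccc9)cc4O[C@H](c7ccc(OCc9ccccc9)c(OCc9ccccc9)c7)[C@@H]3O[Si](C)(C)C(C)(C)C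
A3 | alternative 1 | benzannulation product, top unit joined at C4 to C8 of a differentiated phloroglucinol (free C8a hydroxyl, C7 triisopropylsilyl ether, C5 benzyl ether, C4a silyloxymethyl) | CC(C)(C)[Si](C)(C)OCc2c(OCc9ccccc9)cc(O[Si](C(C)C)(C(C)C)C(C)C)c([C@H]3c4c(OCc9ccccc9)cc(OCc9ccccc9)cc4O[C@H](c7ccc(OCc9ccccc9)c(OCc9ccccc9)c7)[C@@H]3O[Si](C)(C)C(C)(C)C)c2O
A4 | alternative 2 | (E)-enone of the bis-silylated dimer, C8–CH=CH–C(=O)–[3,4-bis(benzyloxy)phenyl] | CC(C)(C)[Si](C)(C)O[C@@H]1[C@@H](c2c(OCc9ccccc9)cc(OCc9ccccc9)c3c2O[C@H](c7ccc(OCc9ccccc9)c(OCc9ccccc9)c7)[C@@H](O[Si](C)(C)C(C)(C)C)C3)c2c(OCc9ccccc9)cc(OCc9ccccc9)c(/C=C/C(=O)c7ccc(OCc9ccccc9)c(OCc9ccccc9)c7)c2O[C@@H]1c7cc(OCc9ccccc9)c(OCc9ccccc9)c(OCc9ccccc9)c7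
A5 | alternative 2 | 3,5-bis(benzyloxy)phenol | Oc1cc(OCc9ccccc9)cc(OCc9ccccc9)c1
A6 | alternative 2 | trimer skeleton with the top unit as a 2-aryl-4H-chromene | CC(C)(C)[Si](C)(C)O[C@@H]1[C@@H](c2c(OCc9ccccc9)cc(OCc9ccccc9)c3c2O[C@H](c7ccc(OCc9ccccc9)c(OCc9ccccc9)c7)[C@@H](O[Si](C)(C)C(C)(C)C)C3)c2c(OCc9ccccc9)cc(OCc9ccccc9)c([C@H]3c4c(OCc9ccccc9)cc(OCc9ccccc9)cc4OC(c7ccc(OCc9ccccc9)c(OCc9ccccc9)c7)=C3)c2O[C@@H]1c7cc(OCc9ccccc9)c(OCc9ccccc9)c(OCc9ccccc9)c7
A7 | alternative 3 | 3,4-bis(benzyloxy)benzaldehyde (identical with 15) | O=Cc1ccc(OCc9ccccc9)c(OCc9ccccc9)c1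
A8 | alternative 3 | (Z)-2-[2,4-bis(benzyloxy)-6-hydroxyphenyl]ethenyl 3,4,5-tris(benzyloxy)benzoate | O=C(O/C=C\c7c(O)cc(OCc9ccccc9)cc7OCc9ccccc9)c8cc(OCc9ccccc9)c(OCc9ccccc9)c(OCc9ccccc9)c8
A9 | alternative 3 | perbenzylated epigallocatechin gallate-(4β→8)-catechin gallate with free C8 on the upper unit | O=C(O[C@@H]1[C@@H](c2c(OCc9ccccc9)cc(OCc9ccccc9)c3c2O[C@H](c7ccc(OCc9ccccc9)c(OCc9ccccc9)c7)[C@@H](OC(=O)c8cc(OCc9ccccc9)c(OCc9ccccc9)c(OCc9ccccc9)c8)C3)c2c(OCc9ccccc9)cc(OCc9ccccc9)cc2O[C@@H]1c7cc(OCc9ccccc9)c(OCc9ccccc9)c(OCc9ccccc9)c7)c8cc(OCc9ccccc9)c(OCc9ccccc9)c(OCc9ccccc9)c8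
A10 | alternative 3 | perbenzylated target trimer (identical with 23) | O=C(O[C@@H]1[C@@H](c2c(OCc9ccccc9)cc(OCc9ccccc9)c3c2O[C@H](c7ccc(OCc9ccccc9)c(OCc9ccccc9)c7)[C@@H](OC(=O)c8cc(OCc9ccccc9)c(OCc9ccccc9)c(OCc9ccccc9)c8)C3)c2c(OCc9ccccc9)cc(OCc9ccccc9)c([C@H]3c4c(OCc9ccccc9)cc(OCc9ccccc9)cc4O[C@H](c7ccc(OCc9ccccc9)c(OCc9ccccc9)c7)[C@@H]3OC(=O)c8cc(OCc9ccccc9)c(OCc9ccccc9)c(OCc9ccccc9)c8)c2O[C@@H]1c7cc(OCc9ccccc9)c(OCc9ccccc9)c(OCc9ccccc9)c7)c8cc(OCc9ccccc9)c(OCc9ccccc9)c(OCc9ccccc9)c8
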